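**Balance first.** A closed flask keeps every unit of starting material charged, so whatever has left the starting material and is not target sits in something unread.

the same everywhere: starting material 0.050 M
- green: catalyst 1 mol%; run made earlier
- flask: catalyst 0.5 mol%; time 8.0 h

green run (percent of the starting material charged)

| time / min | target / % | starting material / % |
|---|---|---|
| 3.00 | 8 | 85 |
| 10.0 | 22 | 62 |
| 15.0 | 26 | 57 |
| 25.0 | 32 | 32 |
| 40.0 | 39 | 18 |
| 50.0 | 43 | 12 |

(scatter of a reading: 2 percentage points)

- no earlier run changes the charge of catalyst; that part of a forecast is a guess

- the best time, 8.0 h at the latest, for target
- the amount of target, in percent of the starting material charged, at that time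
- earliest time at which at least nineteen twentieths of that best amount are there
- latest time at which they still are

**The split.** At 10.0 min the green run holds 22% target and 16.0% unread material. That gives 1.38 for the split, target gained over starting material lost elsewhere (the selectivity factor), a reading carrying the scatter, above the even case of 1.

**Turning time.** The green share of consumed starting material found as target falls from 57.9% at 10.0 min to 48.9% at 50.0 min. At that last share the 12% of starting material then left in the green run stands for about 5.86% of target, while the falling share, read through the scatter, suggests that target itself leaks away.

**Turning catalyst.** No run shows half the catalyst, so this reckoning guesses that [catalyst] enters the target step and not the other. The reckoned split for the flask is then 0.688, below the even case, which puts 40.7% of the charge into target before any loss.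

**The forecast.** It differs here, “Guessing both steps are first order in catalyst”, and gives 44% at 2 h, with a window from 1.33 h to 3 h.

**The flask.** The flask peaks at 26.4% after 1.09 h, its window running from 0.748 h to 1.57 h; the green run's highest target up to its last reading, 40.5% without the scatter, goes to 25.7% with the catalyst changed and is 40.6% with the time changed.

    starting material + catalyst → catalyst + target (k = 0.820 M⁻¹ s⁻¹)
    starting material → side product (k = 2.90 × 10⁻⁴ s⁻¹)
    target ⇌ isomer of the product (K = 2.40, k = 1.30 × 10⁻⁴ s⁻¹)

**The split again.** In the flask, starting material has a half-life of 0.66 h by the step to side product alone, shorter than the 0.94 h of the catalysed step alone, a split of 0.702. At 8.00 h target and isomer of the product together stand to side product in the flask as 0.707, beside the 0.688 reckoned. For the neighbour flask with 2 mol% of catalyst the green split scales to 2.75, and that neighbour ends with the same ratio at 2.83, holding 26.1% side product.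

The runs are calculated for substances that don't exist.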